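**Retrosynthetic overview** (chain numbering C1 = alkyne terminus to C15 = ethyl terminus; the ring is O plus C7–C13)
1. Target ⇒ C12 bromide by inversion of a C12 alcohol; C6 acetate; (E)-enyne from a C6 allyl group by cross-metathesis and Colvin homologation; C6 carbinol by chelation-controlled allylation of a C6 aldehyde.
2. The C13 ethyl group and the C12 oxygen both come from one lactone carbonyl at C13 (thionolactone ethylation with radical reduction; enolate hydroxylation).
3. The oxocene, the only ring, is formed once: its O–C7 bond is made by Baeyer–Villiger ring expansion of (2R)-2-[(benzyloxy)methyl]cyclohept-4-en-1-one.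
4. Enabling feature: the ring is one oxygen bridging a seven-carbon chain C7–C13 with the cis C9=C10 alkene opposite the oxygen, and C13 (O-bound, ethyl-bearing, next to C12–Br) can stand at the acyl level. Removing the oxygen therefore leaves cyclohept-4-en-1-one with C=O at C13 and the stereogenic α-carbon C7 as migrating group.
5. The ketone comes from cyclohept-4-en-1-one by RAMP-hydrazone alkylation, which sets C7.

Key step: step 4

Assumption: cyclohept-4-en-1-one is taken as purchasable (otherwise ring-closing metathesis of nona-1,8-dien-5-one gives it). Names use ring locants (O1, C2 = C13, C3 = C12, C8 = C7); the Why lines use the chain numbering.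

**Step 1**
Reactants: 1 cyclohept-4-en-1-one; 2 (R)-1-amino-2-(methoxymethyl)pyrrolidine (RAMP)
Product: 3 (R)-N-(cyclohept-4-en-1-ylidene)-2-(methoxymethyl)pyrrolidin-1-amine
Conditions: neat, 60 °C, then removal of water under vacuum
Reagents that add atoms: none
Why: Hydrazone condensation of a symmetric ketone with the RAMP auxiliary; no stereocenter is formed.

**Step 2**
Reactants: 3 RAMP hydrazone
Product: 5 (R)-N-[(2S)-2-[(benzyloxy)methyl]cyclohept-4-en-1-ylidene]-2-(methoxymethyl)pyrrolidin-1-amine (C=N geometry not defined; the 2S label is a priority effect and the spatial arrangement is that of the 2R ketone), via lithium azaenolate 4 (not isolated)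
Conditions: LiN(iPr)2, THF, 0 °C; then BnOCH2Cl, −95 °C to rt
Reagents that add atoms: benzyl chloromethyl ether, ClCOCc1ccccc1
Why: Enders RAMP-hydrazone α-alkylation: the chelated azaenolate 4 should be alkylated on the face away from the methoxymethyl arm, which sets C7 in the sense of the (R)-ketone.

**Step 3**
Reactants: 5 alkylated hydrazone
Product: 6 (2R)-2-[(benzyloxy)methyl]cyclohept-4-en-1-one
Conditions: saturated aq. oxalic acid, Et2O, rt
Reagents that add atoms: water, O
Why: Mild two-phase acidic hydrazone hydrolysis should release the α-substituted ketone without enolising C7 and returns the auxiliary.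

**Step 4**
Reactants: 6 (2R)-2-[(benzyloxy)methyl]cyclohept-4-en-1-one
Product: 8 (5Z,8R)-8-[(benzyloxy)methyl]-3,4,7,8-tetrahydro-2H-oxocin-2-one, via silylated Criegee adduct 7 (not isolated)
Conditions: Me3SiOOSiMe3 (2 equiv), Me3SiOTf (10 mol %), CH2Cl2, −40 to −20 °C
Reagents that add atoms: bis(trimethylsilyl) peroxide, C[Si](C)(C)OO[Si](C)(C)C
Why: Baeyer–Villiger ring expansion: the Me3SiOTf-activated ketone adds the silyl peroxide to give Criegee adduct 7, in which C7 migrates from the former carbonyl carbon C13 to the proximal peroxide oxygen as hexamethyldisiloxane leaves, so the new O–C7 bond closes the eight-membered lactone. The closest known reaction type is the silyl-peroxide Baeyer–Villiger oxidation of 2-alkylcycloalkanones, including cycloheptanone-to-oxocanone expansions. The ring is closed by a one-atom ring expansion through a concerted suprafacial 1,2-shift, not by a medium-ring cyclisation, so no end-to-end closure penalty or high dilution is involved. No new stereocenter is made: C7 migrates with retention, so the configuration set in step 2 becomes the (R)-configured C–O stereocenter of the ring. The step needs regioselectivity (C7 and not the C12 methylene must migrate), which the secondary, more substituted nature of C7 secures, and chemoselectivity for the ketone over the isolated cis C9=C10 alkene, which the non-epoxidising silyl peroxide/Me3SiOTf system secures. The low temperature and non-basic medium should also keep the β-benzyloxy ketone from eliminating or epimerising before it is oxidised.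

**Step 5**
Reactants: 8 lactone
Product: 10 (3R,5Z,8R)-8-[(benzyloxy)methyl]-3-hydroxy-3,4,7,8-tetrahydro-2H-oxocin-2-one, via potassium lactone enolate 9 (not isolated)
Conditions: KN(SiMe3)2, THF, −78 °C; then 3-phenyl-2-(phenylsulfonyl)oxaziridine; NH4Cl quench
Reagents that add atoms: 3-phenyl-2-(phenylsulfonyl)oxaziridine, O=S(=O)(N1OC1c1ccccc1)c1ccccc1
Why: Davis enolate hydroxylation: the oxaziridine should attack enolate 9 on the less hindered outer face of the tub-shaped ring, which is expected to place the C12 hydroxyl cis to the C7 substituent (3R).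

**Step 6**
Reactants: 10 hydroxy lactone
Product: 11 (3R,5Z,8R)-8-[(benzyloxy)methyl]-3-[(tert-butyldimethylsilyl)oxy]-3,4,7,8-tetrahydro-2H-oxocin-2-one
Conditions: tBuMe2SiOTf, 2,6-lutidine, CH2Cl2, −78 to 0 °C
Reagents that add atoms: tert-butyldimethylsilyl triflate, CC(C)(C)[Si](C)(C)OS(=O)(=O)C(F)(F)F
Why: Silylation of the secondary alcohol with a silyl triflate protects C12–OH for the organometallic and radical steps; no stereocenter is touched.

**Step 7**
Reactants: 11 silyloxy lactone
Product: 12 (3R,5Z,8R)-8-[(benzyloxy)methyl]-3-[(tert-butyldimethylsilyl)oxy]-3,4,7,8-tetrahydro-2H-oxocine-2-thione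
Conditions: Lawesson's reagent, toluene, 110 °C
Reagents that add atoms: Lawesson's reagent, COc1ccc(cc1)P1(=S)SP(=S)(S1)c1ccc(OC)cc1
Why: Thionation of the lactone carbonyl with Lawesson's reagent gives the thionolactone, whose C=S carbon accepts a carbon nucleophile without ring opening.

**Step 8**
Reactants: 12 thionolactone
Product: 14 (3R,5Z,8R)-8-[(benzyloxy)methyl]-3-[(tert-butyldimethylsilyl)oxy]-2-ethyl-2-(methylsulfanyl)-3,4,7,8-tetrahydro-2H-oxocine (both C2 epimers), via lithium thiolate adduct 13 (not isolated)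
Conditions: EtLi, THF, −78 °C; then MeI, −78 °C to rt
Reagents that add atoms: ethyllithium, [Li]CC; iodomethane, CI
Why: Thionolactone alkylation: carbophilic addition of the organolithium gives tetrahedral thiolate 13, which does not collapse to a ring-opened ketone and is trapped by S-methylation, so ethyl enters at C13 with the ring intact; the C13 configuration does not matter here.

**Step 9**
Reactants: 14 mixed O,S-ketal
Product: 16 (2R,3R,5Z,8R)-8-[(benzyloxy)methyl]-3-[(tert-butyldimethylsilyl)oxy]-2-ethyl-3,4,7,8-tetrahydro-2H-oxocine, via anomeric radical 15 (not isolated)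
Conditions: Ph3SnH, AIBN (cat.), toluene, 110 °C
Reagents that add atoms: none
Why: Radical desulfurisation of the O,S-ketal: radical 15 should take hydrogen on the face anti to the neighbouring silyloxy group, giving the cis C7/C13 arrangement typical of this reduction and setting C13 as R.

**Step 10**
Reactants: 16 benzyl ether
Product: 17 [(2R,3R,5Z,8R)-3-[(tert-butyldimethylsilyl)oxy]-2-ethyl-3,4,7,8-tetrahydro-2H-oxocin-8-yl]methanol
Conditions: Na, NH3(l), THF, −78 °C; NH4Cl
Reagents that add atoms: none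
Why: Dissolving-metal cleavage of the benzyl ether frees the C6 primary alcohol while the isolated alkene, the silyl ether and the ring ether should be inert.

**Step 11**
Reactants: 17 primary alcohol
Product: 18 (2R,3R,5Z,8R)-3-[(tert-butyldimethylsilyl)oxy]-2-ethyl-3,4,7,8-tetrahydro-2H-oxocine-8-carbaldehyde
Conditions: Dess–Martin periodinane, NaHCO3, CH2Cl2, 0 °C to rt
Reagents that add atoms: none
Why: Buffered Dess–Martin oxidation should give the α-alkoxy aldehyde without epimerising C7; the aldehyde is used at once.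

**Step 12**
Reactants: 18 aldehyde
Product: 19 (1R)-1-[(2R,3R,5Z,8R)-3-[(tert-butyldimethylsilyl)oxy]-2-ethyl-3,4,7,8-tetrahydro-2H-oxocin-8-yl]but-3-en-1-ol
Conditions: MgBr2·OEt2, allylSnBu3, CH2Cl2, −78 to −20 °C
Reagents that add atoms: allyltributylstannane, C=CC[Sn](CCCC)(CCCC)CCCC
Why: Chelation-controlled (Cram-chelate) allylation: MgBr2 bridges the aldehyde oxygen and the ring oxygen and the stannane attacks the face bearing the C7 hydrogen, which should give the threo (6R,7R) alcohol.

**Step 13**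
Reactants: 19 homoallylic alcohol
Product: 20 (2E,5R)-5-[(2R,3R,5Z,8R)-3-[(tert-butyldimethylsilyl)oxy]-2-ethyl-3,4,7,8-tetrahydro-2H-oxocin-8-yl]-5-hydroxypent-2-enal
Conditions: second-generation Grubbs catalyst (H2IMes)(PCy3)Cl2Ru=CHPh (5 mol %), crotonaldehyde (5 equiv), CH2Cl2, 40 °C
Reagents that add atoms: (E)-but-2-enal, C/C=C/C=O
Why: Olefin cross-metathesis of the terminal alkene with crotonaldehyde should give the (E)-enal under thermodynamic control, while the little-strained, flanked ring alkene is expected to stay closed.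

**Step 14**
Reactants: 20 enal
Product: 21 (1R,3E)-1-[(2R,3R,5Z,8R)-3-[(tert-butyldimethylsilyl)oxy]-2-ethyl-3,4,7,8-tetrahydro-2H-oxocin-8-yl]hex-3-en-5-yn-1-ol
Conditions: Me3SiCHN2, n-BuLi (2.5 equiv each), THF, −78 to 0 °C
Reagents that add atoms: trimethylsilyldiazomethane, C[Si](C)(C)C=[N+]=[N-]
Why: Colvin rearrangement: the lithiated silyldiazomethane adds to the aldehyde and silanolate and N2 are lost with a 1,2-hydrogen shift to give the terminal alkyne, leaving the (E)-alkene untouched; the extra equivalent covers the free hydroxyl.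

**Step 15**
Reactants: 21 enyne alcohol
Product: 22 (1R,3E)-1-[(2R,3R,5Z,8R)-3-[(tert-butyldimethylsilyl)oxy]-2-ethyl-3,4,7,8-tetrahydro-2H-oxocin-8-yl]hex-3-en-5-yn-1-yl acetate
Conditions: Ac2O, pyridine, DMAP (cat.), CH2Cl2, rt
Reagents that add atoms: acetic anhydride, CC(=O)OC(C)=O
Why: DMAP-catalysed acylation of the C6 secondary alcohol installs the acetate of the target.

**Step 16**
Reactants: 22 silyl ether acetate
Product: 23 (1R,3E)-1-[(2R,3R,5Z,8R)-2-ethyl-3-hydroxy-3,4,7,8-tetrahydro-2H-oxocin-8-yl]hex-3-en-5-yn-1-yl acetate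
Conditions: HF·pyridine, pyridine, THF, 0 °C to rt
Reagents that add atoms: none
Why: Fluoride-mediated desilylation under buffered conditions should free the C12 alcohol and leave the acetate and the enyne intact.

**Step 17**
Reactants: 23 C12 alcohol
Product: 24 (1R,3E)-1-[(2R,3S,5Z,8R)-3-bromo-2-ethyl-3,4,7,8-tetrahydro-2H-oxocin-8-yl]hex-3-en-5-yn-1-yl acetate (target)
Conditions: CBr4, P(n-C8H17)3, toluene, 70 °C
Reagents that add atoms: carbon tetrabromide, BrC(Br)(Br)Br
Why: Appel-type bromination: bromide displaces the phosphonium-activated C12 oxygen by SN2 with inversion, turning the (12R)-alcohol into the (12S)-bromide trans to the ethyl group.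

**Compound list**
1 | cyclohept-4-en-1-one | O=C1CC/C=C\CC1 | starting material
2 | (R)-1-amino-2-(methoxymethyl)pyrrolidine (RAMP) | COC[C@H]1CCCN1N | starting material
3 | (R)-N-(cyclohept-4-en-1-ylidene)-2-(methoxymethyl)pyrrolidin-1-amine | COC[C@H]1CCCN1N=C1CC/C=C\CC1 | intermediate
4 | lithium azaenolate of 3 (not isolated) | COC[C@H]1CCCN1N([Li])C1=CC/C=C\CC1 | intermediate
5 | (R)-N-[(2S)-2-[(benzyloxy)methyl]cyclohept-4-en-1-ylidene]-2-(methoxymethyl)pyrrolidin-1-amine | COC[C@H]1CCCN1N=C1CC/C=C\C[C@@H]1COCc1ccccc1 | intermediate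
6 | (2R)-2-[(benzyloxy)methyl]cyclohept-4-en-1-one | O=C1CC/C=C\C[C@@H]1COCc1ccccc1 | intermediate
7 | (2R)-2-[(benzyloxy)methyl]-1-(trimethylsilyloxy)-1-(trimethylsilylperoxy)cyclohept-4-ene, either configuration at C1 (not isolated) | C[Si](C)(C)OOC1(O[Si](C)(C)C)CC/C=C\C[C@@H]1COCc1ccccc1 | intermediate
8 | (5Z,8R)-8-[(benzyloxy)methyl]-3,4,7,8-tetrahydro-2H-oxocin-2-one | c1ccccc1COC[C@H]1C/C=C\CCC(=O)O1 | intermediate
9 | potassium enolate of 8 (not isolated) | c1ccccc1COC[C@H]1C/C=C\CC=C(O[K])O1 | intermediate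
10 | (3R,5Z,8R)-8-[(benzyloxy)methyl]-3-hydroxy-3,4,7,8-tetrahydro-2H-oxocin-2-one | c1ccccc1COC[C@H]1C/C=C\C[C@@H](O)C(=O)O1 | intermediate
11 | (3R,5Z,8R)-8-[(benzyloxy)methyl]-3-[(tert-butyldimethylsilyl)oxy]-3,4,7,8-tetrahydro-2H-oxocin-2-one | c1ccccc1COC[C@H]1C/C=C\C[C@@H](O[Si](C)(C)C(C)(C)C)C(=O)O1 | intermediate
12 | (3R,5Z,8R)-8-[(benzyloxy)methyl]-3-[(tert-butyldimethylsilyl)oxy]-3,4,7,8-tetrahydro-2H-oxocine-2-thione | c1ccccc1COC[C@H]1C/C=C\C[C@@H](O[Si](C)(C)C(C)(C)C)C(=S)O1 | intermediate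
13 | lithium (3R,5Z,8R)-8-[(benzyloxy)methyl]-3-[(tert-butyldimethylsilyl)oxy]-2-ethyl-3,4,7,8-tetrahydro-2H-oxocine-2-thiolate, both C2 epimers (not isolated) | c1ccccc1COC[C@H]1C/C=C\C[C@@H](O[Si](C)(C)C(C)(C)C)C(CC)(S[Li])O1 | intermediate
14 | (3R,5Z,8R)-8-[(benzyloxy)methyl]-3-[(tert-butyldimethylsilyl)oxy]-2-ethyl-2-(methylsulfanyl)-3,4,7,8-tetrahydro-2H-oxocine, both C2 epimers | c1ccccc1COC[C@H]1C/C=C\C[C@@H](O[Si](C)(C)C(C)(C)C)C(CC)(SC)O1 | intermediate
15 | (3R,5Z,8R)-8-[(benzyloxy)methyl]-3-[(tert-butyldimethylsilyl)oxy]-2-ethyl-3,4,7,8-tetrahydro-2H-oxocin-2-yl radical (not isolated) | c1ccccc1COC[C@H]1C/C=C\C[C@@H](O[Si](C)(C)C(C)(C)C)[C](CC)O1 | intermediate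
16 | (2R,3R,5Z,8R)-8-[(benzyloxy)methyl]-3-[(tert-butyldimethylsilyl)oxy]-2-ethyl-3,4,7,8-tetrahydro-2H-oxocine | c1ccccc1COC[C@H]1C/C=C\C[C@@H](O[Si](C)(C)C(C)(C)C)[C@@H](CC)O1 | intermediate
17 | [(2R,3R,5Z,8R)-3-[(tert-butyldimethylsilyl)oxy]-2-ethyl-3,4,7,8-tetrahydro-2H-oxocin-8-yl]methanol | OC[C@H]1C/C=C\C[C@@H](O[Si](C)(C)C(C)(C)C)[C@@H](CC)O1 | intermediate
18 | (2R,3R,5Z,8R)-3-[(tert-butyldimethylsilyl)oxy]-2-ethyl-3,4,7,8-tetrahydro-2H-oxocine-8-carbaldehyde | O=C[C@H]1C/C=C\C[C@@H](O[Si](C)(C)C(C)(C)C)[C@@H](CC)O1 | intermediate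
19 | (1R)-1-[(2R,3R,5Z,8R)-3-[(tert-butyldimethylsilyl)oxy]-2-ethyl-3,4,7,8-tetrahydro-2H-oxocin-8-yl]but-3-en-1-ol | C=CC[C@@H](O)[C@H]1C/C=C\C[C@@H](O[Si](C)(C)C(C)(C)C)[C@@H](CC)O1 | intermediate
20 | (2E,5R)-5-[(2R,3R,5Z,8R)-3-[(tert-butyldimethylsilyl)oxy]-2-ethyl-3,4,7,8-tetrahydro-2H-oxocin-8-yl]-5-hydroxypent-2-enal | O=C/C=C/C[C@@H](O)[C@H]1C/C=C\C[C@@H](O[Si](C)(C)C(C)(C)C)[C@@H](CC)O1 | intermediate
21 | (1R,3E)-1-[(2R,3R,5Z,8R)-3-[(tert-butyldimethylsilyl)oxy]-2-ethyl-3,4,7,8-tetrahydro-2H-oxocin-8-yl]hex-3-en-5-yn-1-ol | C#C/C=C/C[C@@H](O)[C@H]1C/C=C\C[C@@H](O[Si](C)(C)C(C)(C)C)[C@@H](CC)O1 | intermediate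
22 | (1R,3E)-1-[(2R,3R,5Z,8R)-3-[(tert-butyldimethylsilyl)oxy]-2-ethyl-3,4,7,8-tetrahydro-2H-oxocin-8-yl]hex-3-en-5-yn-1-yl acetate | C#C/C=C/C[C@@H](OC(C)=O)[C@H]1C/C=C\C[C@@H](O[Si](C)(C)C(C)(C)C)[C@@H](CC)O1 | intermediate
23 | (1R,3E)-1-[(2R,3R,5Z,8R)-2-ethyl-3-hydroxy-3,4,7,8-tetrahydro-2H-oxocin-8-yl]hex-3-en-5-yn-1-yl acetate | C#C/C=C/C[C@@H](OC(C)=O)[C@H]1C/C=C\C[C@@H](O)[C@@H](CC)O1 | intermediate
24 | (1R,3E)-1-[(2R,3S,5Z,8R)-3-bromo-2-ethyl-3,4,7,8-tetrahydro-2H-oxocin-8-yl]hex-3-en-5-yn-1-yl acetate | C#C/C=C/C[C@@H](OC(C)=O)[C@H]1C/C=C\C[C@H](Br)[C@@H](CC)O1 | target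

**Step count and risks**
Total step count: 17. Longest linear sequence: 17 steps, from cyclohept-4-en-1-one.

Steps most likely to fail:

Step 4. The ring expansion of a cycloheptanone is slow, so oxidation of the ring alkene, loss of regiocontrol in the migration, or epimerisation at C7 before oxidation may intervene. The fallback sets out from ketone 6 and masks the alkene: Br2 in CH2Cl2 at −78 °C should give the trans-dibromide (2R)-2-[(benzyloxy)methyl]-4,5-dibromocycloheptan-1-one F1. A peracid Baeyer–Villiger oxidation (CF3CO3H, Na2HPO4, CH2Cl2, 0 °C), now free of any alkene, should give (8R)-8-[(benzyloxy)methyl]-5,6-dibromooxocan-2-one F2. Zn dust in AcOH/EtOH should then restore the cis alkene by anti elimination, and the route is rejoined at lactone 8.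

Step 5. Facial selectivity in the enolate oxidation may be poor or reversed. The fallback sets out from lactone 8 through the same oxidation, which would then give mainly the epimer (3S,5Z,8R)-8-[(benzyloxy)methyl]-3-hydroxy-3,4,7,8-tetrahydro-2H-oxocin-2-one F3. A Mitsunobu inversion with chloroacetic acid (PPh3, DIAD, THF, 0 °C) should give (3R,5Z,8R)-8-[(benzyloxy)methyl]-2-oxo-3,4,7,8-tetrahydro-2H-oxocin-3-yl chloroacetate F4. Thiourea with NaHCO3 in EtOH should remove the chloroacetyl group without opening the lactone, and the route is rejoined at hydroxy lactone 10.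

Step 8 (with step 7 before it). Enethiolisation or ring opening may outrun carbophilic addition at the hindered thiocarbonyl, or thionation next to the silyloxy group may stall. The fallback sets out from silyloxy lactone 11 and avoids sulfur: Takai–Utimoto ethylidenation (CH3CHBr2, Zn, TiCl4, TMEDA, PbCl2 cat., THF) should give the enol ether (2Z,3R,5Z,8R)-8-[(benzyloxy)methyl]-3-[(tert-butyldimethylsilyl)oxy]-2-ethylidene-3,4,7,8-tetrahydro-2H-oxocine F5. Ionic hydrogenation (Et3SiH, CF3CO2H, CH2Cl2, −78 °C) protonates the exocyclic carbon and should deliver hydride to the ring oxocarbenium anti to the silyloxy group, and the route is rejoined at ether 16.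

**Further compounds**
F1 | step 4 | (2R)-2-[(benzyloxy)methyl]-4,5-dibromocycloheptan-1-one (trans-dibromide, either trans diastereomer) | c1ccccc1COC[C@H]1CC(Br)C(Br)CCC1=O
F2 | step 4 | (8R)-8-[(benzyloxy)methyl]-5,6-dibromooxocan-2-one (trans-dibromide) | c1ccccc1COC[C@H]1CC(Br)C(Br)CCC(=O)O1
F3 | step 5 | (3S,5Z,8R)-8-[(benzyloxy)methyl]-3-hydroxy-3,4,7,8-tetrahydro-2H-oxocin-2-one | c1ccccc1COC[C@H]1C/C=C\C[C@H](O)C(=O)O1
F4 | step 5 | (3R,5Z,8R)-8-[(benzyloxy)methyl]-2-oxo-3,4,7,8-tetrahydro-2H-oxocin-3-yl chloroacetate | c1ccccc1COC[C@H]1C/C=C\C[C@@H](OC(=O)CCl)C(=O)O1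
F5 | step 8 | (2Z,3R,5Z,8R)-8-[(benzyloxy)methyl]-3-[(tert-butyldimethylsilyl)oxy]-2-ethylidene-3,4,7,8-tetrahydro-2H-oxocine | c1ccccc1COC[C@H]1C/C=C\C[C@@H](O[Si](C)(C)C(C)(C)C)/C(=C/C)O1
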